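Begin at the late end: birch, the flask asked about, has been followed to 120 min and must be answered at 4.0 h, while elm, run earlier with twice the coupling partner, has already reached that hour.

common to all: substrate 0.80 M

| flask | coupling partner | remark | time |
|---|---|---|---|
| birch | 1.2 equiv | the very flask that is asked about, followed so far |  |
| elm | 2.4 equiv | run made earlier |  |
| flask | 1.20 equiv |  | 4.0 h |

- birch (time / min: target / %, isomer of the product / %, substrate / %): 30.0: 17.8, 10.2, 53.7; 60.0: 31.9, 17.9, 29.0; 90.0: 35.8, 20.1, 16.9; 120: 35.1, 20.2, 12.6
- elm (time / h: target / %, isomer of the product / %, substrate / %): 0.333: 25.4, 13.3, 40.8; 0.667: 38.2, 20.8, 18.6; 1.50: 45.4, 24.6, 1.8; 4.00: 41.7, 23.6, 0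

(readings scatter by 1 percentage point)

1. ratio of target to isomer of the product at 4.0 min
2. ratio of target to isomer of the product at 30 min
3. ratio of target to isomer of the product at 4.0 h
4. which of target and isomer of the product there is more of at 4.0 h

Apply the bench rule for two products that rise together and replace the curve of [target]/[isomer of the product] in birch by its mean, 1.76, and call this reading the split, a selectivity factor between the two products. Check the error this makes: the last birch ratio lies 0.0239 below the split, and the scatter of that ratio is 0.0992, so the error is less than the scatter; take the split for 30 min and, with wider doubt since no reading stands there, for 4.0 min.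

Look for the border in elm, where from 1.50 h to 4.00 h target falls 3.7 percentage points and isomer of the product 1 point. The ratio of these falls, 3.70, stands above the split, so the mean of the birch readings need not hold out to the last elm reading, though this is a faint sign, each fall carrying 1.4 points of scatter. Trim the split by the sag of the elm ratio over that stretch, assuming birch sags alike, and commit to 1.69 at 4.0 h, with target ahead.

The forecast gives 1.78, 1.77, 1.7 and target ahead, on the ground that “the two products appear to form in a nearly fixed ratio”, which puts it slightly above my split early and close to my trimmed value late.

The birch flask gives 1.77 at 4.0 min, 1.74 at 30 min and 1.68 at 4.0 h, which is 0.953 of the split, with target ahead at 35.7 % against 21.3 %, and its steps are these: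

    intermediate ⇌ target (K = 4.23, k = 0.114 min⁻¹)
    substrate + coupling partner → intermediate + released group (k = 0.0240 L mol⁻¹ min⁻¹)
    substrate + released group → side product (k = 0.0154 L mol⁻¹ min⁻¹)
    target → over-reaction product (k = 0.00133 min⁻¹)
    intermediate ⇌ isomer of the product (K = 2.40, k = 0.0642 min⁻¹)

Birch holds 22.6 % of side product after 4.00 h, yet taking that loss away leaves the ratio where it stands. Carry the split to a neighbour flask charged with 0.300 equiv of coupling partner: its 8.11 % of isomer of the product after 4.00 h gives 14.3 % of target, and that neighbour flask holds 13.6 %.

All runs stem from a simulated flask with constants of no real substance; scatter was added.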